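**Retrosynthetic overview**
1. The route rests on the unhindered, E-configured C2=C3 enoate alkene inside the 18-membered macrolactone (ring path C1 to C17 and its ester oxygen, running through N3/C4 of the oxazole), next to the methyl-bearing allylic carbon C4. This bond is made last among the rings, by ring-closing metathesis of a C17 acrylate with the C3 vinyl group.
2. After ring closure the C21=C22 Z-alkene is added by Wittig olefination of a C21 aldehyde with a lactic-acid-derived ylide (C22–C25), followed by fluoride deprotection.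
3. Before ring closure the bromo-oxolane is formed by 5-endo bromoetherification of an (E)-C18=C19 alkene by the C16 hydroxyl. The C15–C17 triad comes from alkoxyallylboration, Nozaki–Hiyama–Kishi coupling and chelation-controlled reduction; C4/C5 come from syn-crotylboration.
4. The oxazole is built first from the (S)-citronellal-derived acid (C13 stereocentre) and L-serine methyl ester; the C6=C7 alkene is set by Horner–Wadsworth–Emmons olefination.
5. Order of ring formation: oxazole (ring A), then bromo-oxolane (ring B), then macrolactone (ring C).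

Key step: step 25

Remark on numbering (used only to name positions): C1 lactone carbonyl, C2=C3 enoate, C4 (methyl), C5 (carbinol), C6=C7 (C7 methyl), C8/C9/C10 = oxazole C4/C5/C2, C11–C14 chain (C13 methyl), C15 (OMe), C16–C19 = oxolane C2–C5 (C17 O-acyl, C18 Br, C19 methyl), C20–C25 side chain (C21=C22, C24 carbinol, C25 acid). The target is (4S,5R,13S,15S,16R,17R,18S,19R,24S; 2E,6E,21Z).
Assumption: allyl methoxymethyl ether 20 is taken as a purchased compound (otherwise one step from allyl alcohol and chloromethyl methyl ether).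

**Ring A and the C6=C7 alkene**

Step 1
Reactants: 1 (S)-citronellal
Product: 2 (6S)-8,8-dimethoxy-2,6-dimethyloct-2-ene
Conditions: HC(OMe)3, MeOH, PPTS (cat.), rt
Reagents that add atoms: trimethyl orthoformate, COC(OC)OC
Why: Acid-catalysed acetalisation with an orthoester as water scavenger masks the aldehyde (later C15) under conditions mild enough to avoid the carbonyl-ene cyclisation of citronellal.

Step 2
Reactants: 2 (6S)-8,8-dimethoxy-2,6-dimethyloct-2-ene
Product: 4 (4S)-6,6-dimethoxy-4-methylhexanal, via ozonide 3 (not isolated)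
Conditions: O3, CH2Cl2, −78 °C; then PPh3, −78 °C → rt
Reagents that add atoms: ozone, [O-][O+]=O
Why: Ozonolysis with reductive work-up cleaves the only alkene to the C10 aldehyde while the acetal and the remote C13 stereocentre are untouched.

Step 3
Reactants: 4 (4S)-6,6-dimethoxy-4-methylhexanal
Product: 5 (4S)-6,6-dimethoxy-4-methylhexanoic acid
Conditions: NaClO2, NaH2PO4, 2-methylbut-2-ene, t-BuOH/H2O, 0 °C → rt
Reagents that add atoms: sodium chlorite, [Na+].[O-]Cl=O
Why: Pinnick oxidation takes the aldehyde to the acid in a phosphate buffer that is mild and brief enough for the dimethyl acetal to survive.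

Step 4
Reactants: 5 (4S)-6,6-dimethoxy-4-methylhexanoic acid, 6 L-serine methyl ester hydrochloride
Product: 7 methyl N-[(4S)-6,6-dimethoxy-4-methylhexanoyl]-L-serinate
Conditions: EDC·HCl, HOBt, N-methylmorpholine, CH2Cl2, 0 °C → rt
Reagents that add atoms: none
Why: Carbodiimide/HOBt amide coupling acylates the amine selectively over the serine hydroxyl.

Step 5
Reactants: 7 methyl N-[(4S)-6,6-dimethoxy-4-methylhexanoyl]-L-serinate
Product: 9 methyl 2-[(3S)-5,5-dimethoxy-3-methylpentyl]-1,3-oxazole-4-carboxylate, via oxazoline 8 (not isolated)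
Conditions: Deoxo-Fluor, CH2Cl2, −20 °C; then BrCCl3, DBU, 0 °C → rt
Reagents that add atoms: none
Why: Fluoride-reagent cyclodehydration of the β-hydroxy amide gives the oxazoline, and bromination/dehydrobromination at the ester-activated C4–H aromatises it to the oxazole (ring A), which removes the serine stereocentre.

Step 6
Reactants: 9 methyl 2-[(3S)-5,5-dimethoxy-3-methylpentyl]-1,3-oxazole-4-carboxylate
Product: 11 1-{2-[(3S)-5,5-dimethoxy-3-methylpentyl]-1,3-oxazol-4-yl}ethan-1-one, via Weinreb amide 10 (not isolated)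
Conditions: MeNHOMe·HCl, i-PrMgCl, THF, −20 °C; then MeMgBr, −20 → 0 °C; aq. NH4Cl
Reagents that add atoms: methylmagnesium bromide, C[Mg]Br; N,O-dimethylhydroxylamine hydrochloride, CNOC.Cl (its atoms stay only in intermediate 10)
Why: Magnesium-amide aminolysis of the ester gives the Weinreb amide, whose stable magnesium chelate takes up exactly one methyl Grignard equivalent and releases the methyl ketone on work-up.

Step 7
Reactants: 11 1-{2-[(3S)-5,5-dimethoxy-3-methylpentyl]-1,3-oxazol-4-yl}ethan-1-one, 12 diethyl [2-(methoxy(methyl)amino)-2-oxoethyl]phosphonate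
Product: 13 (2E)-3-{2-[(3S)-5,5-dimethoxy-3-methylpentyl]-1,3-oxazol-4-yl}-N-methoxy-N-methylbut-2-enamide
Conditions: NaH, THF, 0 → 50 °C; chromatographic removal of the minor Z isomer
Reagents that add atoms: none
Why: Horner–Wadsworth–Emmons olefination of the heteroaryl methyl ketone places the larger oxazolyl group trans to the amide carbonyl, which sets the E-configured C6=C7 alkene with C5 already at the Weinreb-amide level.

Step 8
Reactants: 13 (2E)-3-{2-[(3S)-5,5-dimethoxy-3-methylpentyl]-1,3-oxazol-4-yl}-N-methoxy-N-methylbut-2-enamide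
Product: 14 (2E)-N-methoxy-N-methyl-3-{2-[(3S)-3-methyl-5-oxopentyl]-1,3-oxazol-4-yl}but-2-enamide
Conditions: aq. HCl (1 M), THF, rt
Reagents that add atoms: water, O
Why: Acid hydrolysis of the dimethyl acetal frees the C15 aldehyde; the enamide and oxazole are stable to dilute acid.

**C18–C21 alkenyl iodide**

Step 9
Reactants: 15 but-3-yn-1-ol, 16 4-methoxybenzyl chloride
Product: 17 1-[(but-3-yn-1-yloxy)methyl]-4-methoxybenzene
Conditions: NaH, Bu4NI (cat.), THF/DMF, 0 °C → rt
Reagents that add atoms: none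
Why: Williamson etherification protects the future C21 hydroxyl as its PMB ether.

Step 10
Reactants: 17 1-[(but-3-yn-1-yloxy)methyl]-4-methoxybenzene
Product: 19 1-({[(3E)-4-iodo-3-methylbut-3-en-1-yl]oxy}methyl)-4-methoxybenzene, via alkenylalane 18 (not isolated)
Conditions: AlMe3, Cp2ZrCl2 (0.25 equiv), CH2Cl2, 0 °C → rt; then I2, THF, −30 → 0 °C
Reagents that add atoms: trimethylaluminium, C[Al](C)C; iodine, II
Why: Zirconium-catalysed carboalumination adds methyl and aluminium syn across the terminal alkyne (methyl to the internal carbon), and iodinolysis with retention gives the E-configured trisubstituted alkenyl iodide that becomes C18=C19.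

**C15–C17 triad and ring B**

Step 11
Reactants: 14 (2E)-N-methoxy-N-methyl-3-{2-[(3S)-3-methyl-5-oxopentyl]-1,3-oxazol-4-yl}but-2-enamide, 20 allyl methoxymethyl ether
Product: 22 (2E)-3-{2-[(3S,5S,6S)-5-hydroxy-6-(methoxymethoxy)-3-methyloct-7-en-1-yl]-1,3-oxazol-4-yl}-N-methoxy-N-methylbut-2-enamide, via allylborane 21 (not isolated)
Conditions: 20, s-BuLi, THF, −78 °C; (+)-Ipc2BOMe, −78 °C; BF3·OEt2; then 14, −78 °C; NaOH, H2O2, 0 °C → rt
Reagents that add atoms: (+)-B-methoxydiisopinocampheylborane, COB([C@H]1C[C@H]2C[C@@H]([C@@H]1C)C2(C)C)[C@H]1C[C@H]2C[C@@H]([C@@H]1C)C2(C)C (its atoms stay only in intermediate 21)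
Why: Brown alkoxyallylboration through a chair transition state of the (Z)-γ-alkoxyallylborane gives the syn C15-hydroxy/C16-alkoxy pair, and the isopinocampheyl groups derived from (−)-α-pinene direct attack to the re face of the aldehyde, setting C15 (S) and with it C16.

Step 12
Reactants: 22 (2E)-3-{2-[(3S,5S,6S)-5-hydroxy-6-(methoxymethoxy)-3-methyloct-7-en-1-yl]-1,3-oxazol-4-yl}-N-methoxy-N-methylbut-2-enamide
Product: 23 (2E)-N-methoxy-3-{2-[(3S,5S,6S)-5-methoxy-6-(methoxymethoxy)-3-methyloct-7-en-1-yl]-1,3-oxazol-4-yl}-N-methylbut-2-enamide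
Conditions: NaH, MeI, THF/DMF, 0 °C
Reagents that add atoms: iodomethane, CI
Why: Williamson methylation of the only free hydroxyl installs the C15 methyl ether without touching a stereocentre.

Step 13
Reactants: 23 (2E)-N-methoxy-3-{2-[(3S,5S,6S)-5-methoxy-6-(methoxymethoxy)-3-methyloct-7-en-1-yl]-1,3-oxazol-4-yl}-N-methylbut-2-enamide
Product: 24 (2E)-N-methoxy-3-{2-[(3S,5S,6R)-5-methoxy-6-(methoxymethoxy)-3-methyl-7-oxoheptyl]-1,3-oxazol-4-yl}-N-methylbut-2-enamide
Conditions: OsO4 (cat.), NaIO4, 2,6-lutidine, dioxane/H2O, rt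
Reagents that add atoms: osmium tetroxide, O=[Os](=O)(=O)=O; sodium periodate, [Na+].[O-]I(=O)(=O)=O
Why: Lemieux–Johnson cleavage takes the monosubstituted vinyl group to the C17 aldehyde, because osmylation of the hindered, electron-poor trisubstituted enamide alkene is much slower.

Step 14
Reactants: 24 (2E)-N-methoxy-3-{2-[(3S,5S,6R)-5-methoxy-6-(methoxymethoxy)-3-methyl-7-oxoheptyl]-1,3-oxazol-4-yl}-N-methylbut-2-enamide, 19 1-({[(3E)-4-iodo-3-methylbut-3-en-1-yl]oxy}methyl)-4-methoxybenzene
Product: 25 C17-epimeric allylic alcohols (C15 OMe, C16 OMOM, C17 OH, (E)-C18=C19 alkene carrying the C19 methyl and the 2-(PMB-oxy)ethyl group)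
Conditions: CrCl2, NiCl2 (cat.), DMSO, rt
Reagents that add atoms: none
Why: Nozaki–Hiyama–Kishi coupling joins the alkenyl iodide to the aldehyde with retention of alkene geometry under neutral conditions that spare the Weinreb amide and the base-sensitive β-methoxy aldehyde; the C17 configuration is not needed because it is erased in step 15.

Step 15
Reactants: 25 C17-epimeric allylic alcohols
Product: 26 enone (C17 ketone conjugated to the (E)-C18=C19 alkene; C16 OMOM, C15 OMe)
Conditions: Dess–Martin periodinane, NaHCO3, CH2Cl2, 0 °C → rt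
Reagents that add atoms: none
Why: Dess–Martin oxidation converges both epimers on one enone under buffered, non-epimerising conditions.

Step 16
Reactants: 26 enone
Product: 27 α-hydroxy enone (C16 OH, C17 ketone)
Conditions: TMSOTf, 2,2′-bipyridyl, CH2Cl2, 0 °C → rt; then H2O
Reagents that add atoms: none
Why: Silyl triflate/bipyridyl cleavage of the aliphatic MOM ether goes through a bipyridinium N,O-acetal that water hydrolyses, and it is specific for the acetal-type ether, so the PMB ether, the methyl ether, the enone and the amide remain.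

Step 17
Reactants: 27 α-hydroxy enone
Product: 28 anti-diol, (2E)-3-{2-[(3S,5S,6S,7S,8E)-6,7-dihydroxy-5-methoxy-11-[(4-methoxybenzyl)oxy]-3,9-dimethylundec-8-en-1-yl]-1,3-oxazol-4-yl}-N-methoxy-N-methylbut-2-enamide
Conditions: Zn(BH4)2, Et2O, −30 → 0 °C; aq. NH4Cl
Reagents that add atoms: none
Why: Chelation-controlled 1,2-reduction through the five-membered zinc chelate of the C16 alkoxide and the C17 carbonyl delivers hydride to the face away from the C15 chain and sets C17 anti to C16, while the amide is inert to zinc borohydride.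

Step 18
Reactants: 28 anti-diol
Product: 29 bromo-oxolane alcohol (oxolane O–C16–C17–C18–C19; C17 OH, C18 Br, C19 methyl and 2-(PMB-oxy)ethyl; all stereocentres as in the target)
Conditions: NBS, MeCN, −20 → 0 °C, dark
Reagents that add atoms: N-bromosuccinimide, O=C1CCC(=O)N1Br
Why: 5-endo bromoetherification: the C16 hydroxyl opens the bromonium ion of the (E)-C18=C19 alkene at the tertiary C19 in an anti addition, so C18–Br comes out cis to the C19 methyl, and the alkene face is chosen by allylic 1,3-strain with that methyl and by the preference for bromine trans to the C17 oxygen, which sets C18 (S) and C19 (R).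

Step 19
Reactants: 29 bromo-oxolane alcohol
Product: 30 C17 triethylsilyl ether of 29
Conditions: TESOTf, 2,6-lutidine, CH2Cl2, −78 → 0 °C
Reagents that add atoms: triethylsilyl trifluoromethanesulfonate, CC[Si](CC)(CC)OS(=O)(=O)C(F)(F)F
Why: Silyl triflate silylation protects the hindered C17 hydroxyl temporarily, so that the hydride and boron reagents of the next steps meet no free hydroxyl.

**C4/C5 arm, acrylate and ring C**

Step 20
Reactants: 30 C17 triethylsilyl ether
Product: 31 enal (C5 aldehyde conjugated to C6=C7)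
Conditions: i-Bu2AlH, THF, −78 °C; Rochelle salt
Reagents that add atoms: none
Why: Hydride reduction of the unsaturated Weinreb amide stops at the chelated hemiaminal, which gives the enal on work-up and leaves bromide, silyl ether and PMB ether untouched.

Step 21
Reactants: 31 enal, 32 cis-but-2-ene
Product: 34 syn homoallylic alcohol (C5 OH, C4 methyl, C3 vinyl; C4 S, C5 R), via crotylborane 33 (not isolated)
Conditions: 32, n-BuLi, KOt-Bu, THF, −78 → −45 °C; (+)-Ipc2BOMe, −78 °C; BF3·OEt2; then 31, −78 °C; NaOH, H2O2, 0 °C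
Reagents that add atoms: (+)-B-methoxydiisopinocampheylborane, COB([C@H]1C[C@H]2C[C@@H]([C@@H]1C)C2(C)C)[C@H]1C[C@H]2C[C@@H]([C@@H]1C)C2(C)C (its atoms stay only in intermediate 33)
Why: Brown crotylboration with the (Z)-crotylborane gives the syn methyl/hydroxyl pair through a chair transition state, and the isopinocampheyl groups direct re-face attack on the enal, which sets C5 (R) and C4 (S) and leaves the terminal vinyl group for metathesis.

Step 22
Reactants: 34 syn homoallylic alcohol
Product: 35 C5 tert-butyldimethylsilyl ether of 34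
Conditions: TBSOTf, 2,6-lutidine, CH2Cl2, −78 → 0 °C
Reagents that add atoms: tert-butyldimethylsilyl trifluoromethanesulfonate, CC(C)(C)[Si](C)(C)OS(=O)(=O)C(F)(F)F
Why: Silyl triflate silylation protects the hindered allylic C5 hydroxyl as the ether that lasts to the final step.

Step 23
Reactants: 35 C5 tert-butyldimethylsilyl ether
Product: 36 C17 alcohol (C5 OTBS, C21 OPMB, C3 vinyl)
Conditions: PPTS, MeOH/CH2Cl2, 0 °C → rt
Reagents that add atoms: none
Why: Acid-catalysed methanolysis removes the secondary triethylsilyl ether much faster than the secondary tert-butyldimethylsilyl ether, which frees only the C17 hydroxyl.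

Step 24
Reactants: 36 C17 alcohol, 37 acryloyl chloride
Product: 38 acrylate ester diene (C17 acrylate, C3 vinyl, C5 OTBS, C21 OPMB)
Conditions: i-Pr2NEt, CH2Cl2, −20 → 0 °C
Reagents that add atoms: none
Why: Acylation of the single free hydroxyl with the acid chloride installs the acrylate partner for metathesis.

Step 25
Reactants: 38 acrylate ester diene
Product: 39 macrolide with PMB-protected hydroxyethyl stub
Conditions: second-generation Grubbs catalyst (H2IMes)(PCy3)Cl2Ru=CHPh (10 mol %), toluene (1 mM), 80 °C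
Reagents that add atoms: none
Why: The ruthenium benzylidene initiates at the monosubstituted C3 vinyl group, the new alkylidene adds across the C17 acrylate in a [2+2]/retro-[2+2] sequence and ethylene is lost, which forms the C2=C3 bond and closes the 18-membered lactone (ring C) at that alkene. The closest known reaction type is macrocyclic ring-closing metathesis of an acrylate ester with a terminal alkene by second-generation ruthenium carbenes. No stereocentre is created. The step needs E geometry, which conjugation with C1 and the large ring favour under the reversible conditions, and site selectivity, which the substrate secures because it holds only two terminal alkenes: the trisubstituted C6=C7 alkene on the oxazole is inert and the later C21=C22 alkene is still a PMB-protected hydroxyethyl group. High dilution suppresses oligomers, and the absence of free hydroxyl groups keeps the catalyst from being diverted.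

Step 26
Reactants: 39 macrolide with PMB-protected hydroxyethyl stub
Product: 40 macrolide C21 primary alcohol
Conditions: DDQ, CH2Cl2/pH 7 buffer, 0 °C
Reagents that add atoms: none
Why: Oxidative PMB cleavage by hydride abstraction from the electron-rich benzyl ether frees the C21 hydroxyl without touching the silyl ether, the bromide or the lactone.

Step 27
Reactants: 40 macrolide C21 primary alcohol
Product: 41 macrolide C21 aldehyde
Conditions: Dess–Martin periodinane, NaHCO3, CH2Cl2, 0 °C
Reagents that add atoms: none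
Why: Buffered Dess–Martin oxidation gives the β-alkoxy aldehyde under neutral conditions that avoid β-elimination of the ring oxygen.

**C22–C25 phosphonium salt**

Step 28
Reactants: 42 (R)-lactic acid, 43 pivalaldehyde
Product: 44 (2R,5R)-2-tert-butyl-5-methyl-1,3-dioxolan-4-one
Conditions: p-TsOH (cat.), H2SO4 (cat.), pentane, reflux (Dean–Stark); crystallisation of the cis isomer
Reagents that add atoms: none
Why: Acid-catalysed acetalisation with water removal gives mainly the cis dioxolanone, in which the new acetal centre stores the chirality of the lactate.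

Step 29
Reactants: 44 (2R,5R)-2-tert-butyl-5-methyl-1,3-dioxolan-4-one, 45 allyl bromide
Product: 47 (2R,5S)-2-tert-butyl-5-methyl-5-(prop-2-en-1-yl)-1,3-dioxolan-4-one, via lithium enolate 46 (not isolated)
Conditions: LDA, THF, −78 °C; then 45, −78 → −30 °C
Reagents that add atoms: lithium diisopropylamide, [Li+].CC(C)[N-]C(C)C (lithium stays only in intermediate 46)
Why: Enolate alkylation under self-regeneration of the stereocentre occurs trans to the tert-butyl group, so the allyl group takes the place of the lactate hydrogen with retention and sets the C24 quaternary centre.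

Step 30
Reactants: 47 (2R,5S)-2-tert-butyl-5-methyl-5-(prop-2-en-1-yl)-1,3-dioxolan-4-one
Product: 50 (3S)-3-hydroxy-3-methyloxolan-2-one, via ozonide 48 (not isolated), via hydroxyethyl dioxolanone 49 (not isolated)
Conditions: O3, CH2Cl2, −78 °C; NaBH4, MeOH, −78 → 0 °C; then aq. HCl to pH 2, rt
Reagents that add atoms: ozone, [O-][O+]=O
Why: Ozonolysis with borohydride work-up gives the primary alcohol, which lactonises onto the activated dioxolanone carbonyl with loss of pivalaldehyde; the quaternary centre cannot epimerise.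

Step 31
Reactants: 50 (3S)-3-hydroxy-3-methyloxolan-2-one
Product: 51 [(3S)-3-carboxy-3-hydroxybutyl]triphenylphosphonium bromide
Conditions: Ph3P·HBr, neat (melt), 150 °C
Reagents that add atoms: triphenylphosphine hydrobromide, Br.c1ccc(cc1)P(c1ccccc1)c1ccccc1
Why: Acid-promoted ring opening of the γ-lactone at the O-alkyl carbon by bromide followed by irreversible SN2 capture by triphenylphosphine gives the carboxypropyl-type phosphonium salt; the α-carbonyl tertiary alcohol does not ionise.

Step 32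
Reactants: 51 [(3S)-3-carboxy-3-hydroxybutyl]triphenylphosphonium bromide, 52 2-(trimethylsilyl)ethanol
Product: 53 {(3S)-3-hydroxy-3-methyl-4-oxo-4-[2-(trimethylsilyl)ethoxy]butyl}triphenylphosphonium bromide
Conditions: EDC·HCl, DMAP (cat.), CH2Cl2, 0 °C → rt
Reagents that add atoms: none
Why: Steglich-type esterification masks the acid as a fluoride-labile ester; the hindered tertiary hydroxyl is not acylated.

Step 33
Reactants: 53 {(3S)-3-hydroxy-3-methyl-4-oxo-4-[2-(trimethylsilyl)ethoxy]butyl}triphenylphosphonium bromide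
Product: 54 {(3S)-3-methyl-4-oxo-3-(triethylsilyloxy)-4-[2-(trimethylsilyl)ethoxy]butyl}triphenylphosphonium bromide
Conditions: TESOTf, 2,6-lutidine, CH2Cl2, 0 °C → rt; aq. NaBr wash
Reagents that add atoms: triethylsilyl trifluoromethanesulfonate, CC[Si](CC)(CC)OS(=O)(=O)C(F)(F)F
Why: Silyl triflate silylation caps the tertiary hydroxyl, so that the ylide carries no anionic group that would erode Z-selectivity.

**Side chain and deprotection**

Step 34
Reactants: 41 macrolide C21 aldehyde, 54 {(3S)-3-methyl-4-oxo-3-(triethylsilyloxy)-4-[2-(trimethylsilyl)ethoxy]butyl}triphenylphosphonium bromide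
Product: 56 fully protected target (21Z alkene; C5 OTBS, C24 OTES, C25 2-(trimethylsilyl)ethyl ester), via phosphorus ylide 55 (not isolated)
Conditions: 54, KHMDS, THF, −78 → 0 °C; then 41, −78 → −20 °C
Reagents that add atoms: none
Why: Salt-free Wittig olefination with the non-stabilised ylide closes the cis-oxaphosphetane under kinetic control and gives the C21=C22 Z-alkene, and the low temperature and fast addition to the aldehyde outpace β-elimination and attack on the enoate.

Step 35
Reactants: 56 fully protected target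
Product: 57 target compound CNP0163177.2
Conditions: Bu4NF, AcOH, THF, 0 °C → rt
Reagents that add atoms: none
Why: Fluoride-induced desilylation removes both silyl ethers and fragments the 2-(trimethylsilyl)ethyl ester to the acid in one operation, and the acetic acid buffer protects the macrolactone and the bromide, which has no anti-periplanar hydrogen for elimination.

**Compound list**
1 | (S)-citronellal, (3S)-3,7-dimethyloct-6-enal | C[C@@H](CCC=C(C)C)CC=O | starting material
2 | (6S)-8,8-dimethoxy-2,6-dimethyloct-2-ene | C[C@@H](CCC=C(C)C)CC(OC)OC | intermediate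
3 | ozonide, 3-[(3S)-5,5-dimethoxy-3-methylpentyl]-5,5-dimethyl-1,2,4-trioxolane | CC1(C)OOC(CC[C@H](C)CC(OC)OC)O1 | intermediate
4 | (4S)-6,6-dimethoxy-4-methylhexanal | O=CCC[C@H](C)CC(OC)OC | intermediate
5 | (4S)-6,6-dimethoxy-4-methylhexanoic acid | OC(=O)CC[C@H](C)CC(OC)OC | intermediate
6 | L-serine methyl ester hydrochloride | COC(=O)[C@@H](N)CO.Cl | starting material
7 | methyl N-[(4S)-6,6-dimethoxy-4-methylhexanoyl]-L-serinate | COC(=O)[C@H](CO)NC(=O)CC[C@H](C)CC(OC)OC | intermediate
8 | oxazoline, methyl (4S)-2-[(3S)-5,5-dimethoxy-3-methylpentyl]-4,5-dihydro-1,3-oxazole-4-carboxylate | COC(=O)[C@@H]1COC(CC[C@H](C)CC(OC)OC)=N1 | intermediate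
9 | methyl 2-[(3S)-5,5-dimethoxy-3-methylpentyl]-1,3-oxazole-4-carboxylate | COC(=O)c1coc(CC[C@H](C)CC(OC)OC)n1 | intermediate
10 | Weinreb amide, 2-[(3S)-5,5-dimethoxy-3-methylpentyl]-N-methoxy-N-methyl-1,3-oxazole-4-carboxamide | CON(C)C(=O)c1coc(CC[C@H](C)CC(OC)OC)n1 | intermediate
11 | 1-{2-[(3S)-5,5-dimethoxy-3-methylpentyl]-1,3-oxazol-4-yl}ethan-1-one | CC(=O)c1coc(CC[C@H](C)CC(OC)OC)n1 | intermediate
12 | diethyl [2-(methoxy(methyl)amino)-2-oxoethyl]phosphonate | CCOP(=O)(CC(=O)N(C)OC)OCC | starting material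
13 | (2E)-3-{2-[(3S)-5,5-dimethoxy-3-methylpentyl]-1,3-oxazol-4-yl}-N-methoxy-N-methylbut-2-enamide | CON(C)C(=O)/C=C(\C)c1coc(CC[C@H](C)CC(OC)OC)n1 | intermediate
14 | (2E)-N-methoxy-N-methyl-3-{2-[(3S)-3-methyl-5-oxopentyl]-1,3-oxazol-4-yl}but-2-enamide | CON(C)C(=O)/C=C(\C)c1coc(CC[C@H](C)CC=O)n1 | intermediate
15 | but-3-yn-1-ol | C#CCCO | starting material
16 | 4-methoxybenzyl chloride | COc1ccc(CCl)cc1 | starting material
17 | 1-[(but-3-yn-1-yloxy)methyl]-4-methoxybenzene | C#CCCOCc1ccc(OC)cc1 | intermediate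
18 | alkenylalane, dimethyl[(1E)-4-(4-methoxybenzyloxy)-2-methylbut-1-en-1-yl]alane | C[Al](C)/C=C(\C)CCOCc1ccc(OC)cc1 | intermediate
19 | 1-({[(3E)-4-iodo-3-methylbut-3-en-1-yl]oxy}methyl)-4-methoxybenzene | I/C=C(\C)CCOCc1ccc(OC)cc1 | intermediate
20 | allyl methoxymethyl ether, 3-(methoxymethoxy)prop-1-ene | C=CCOCOC | starting material
21 | allylborane, [(2Z)-3-(methoxymethoxy)prop-2-en-1-yl]diisopinocampheylborane (isopinocampheyl groups from (−)-α-pinene) | COCO/C=C\CB([C@H]1C[C@H]2C[C@@H]([C@@H]1C)C2(C)C)[C@H]1C[C@H]2C[C@@H]([C@@H]1C)C2(C)C | intermediate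
22 | (2E)-3-{2-[(3S,5S,6S)-5-hydroxy-6-(methoxymethoxy)-3-methyloct-7-en-1-yl]-1,3-oxazol-4-yl}-N-methoxy-N-methylbut-2-enamide | CON(C)C(=O)/C=C(\C)c1coc(CC[C@H](C)C[C@H](O)[C@@H](OCOC)C=C)n1 | intermediate
23 | (2E)-N-methoxy-3-{2-[(3S,5S,6S)-5-methoxy-6-(methoxymethoxy)-3-methyloct-7-en-1-yl]-1,3-oxazol-4-yl}-N-methylbut-2-enamide | CON(C)C(=O)/C=C(\C)c1coc(CC[C@H](C)C[C@H](OC)[C@@H](OCOC)C=C)n1 | intermediate
24 | (2E)-N-methoxy-3-{2-[(3S,5S,6R)-5-methoxy-6-(methoxymethoxy)-3-methyl-7-oxoheptyl]-1,3-oxazol-4-yl}-N-methylbut-2-enamide | CON(C)C(=O)/C=C(\C)c1coc(CC[C@H](C)C[C@H](OC)[C@@H](OCOC)C=O)n1 | intermediate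
25 | C17-epimeric allylic alcohols (C15 OMe, C16 OMOM, C17 OH, (E)-C18=C19, C21 OPMB) | CON(C)C(=O)/C=C(\C)c1coc(CC[C@H](C)C[C@H](OC)[C@@H](OCOC)C(O)/C=C(\C)CCOCc2ccc(OC)cc2)n1 | intermediate
26 | enone (C17 ketone, C16 OMOM, (E)-C18=C19) | CON(C)C(=O)/C=C(\C)c1coc(CC[C@H](C)C[C@H](OC)[C@@H](OCOC)C(=O)/C=C(\C)CCOCc2ccc(OC)cc2)n1 | intermediate
27 | α-hydroxy enone (C16 OH, C17 ketone) | CON(C)C(=O)/C=C(\C)c1coc(CC[C@H](C)C[C@H](OC)[C@@H](O)C(=O)/C=C(\C)CCOCc2ccc(OC)cc2)n1 | intermediate
28 | anti-diol, (2E)-3-{2-[(3S,5S,6S,7S,8E)-6,7-dihydroxy-5-methoxy-11-[(4-methoxybenzyl)oxy]-3,9-dimethylundec-8-en-1-yl]-1,3-oxazol-4-yl}-N-methoxy-N-methylbut-2-enamide | CON(C)C(=O)/C=C(\C)c1coc(CC[C@H](C)C[C@H](OC)[C@@H](O)[C@@H](O)/C=C(\C)CCOCc2ccc(OC)cc2)n1 | intermediate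
29 | bromo-oxolane alcohol (C17 OH, C18 Br, Weinreb enamide arm; stereocentres C13, C15–C19 as in the target) | CO[C@@H](C[C@@H](C)CCc1nc(co1)/C(C)=C/C(=O)N(C)OC)[C@H]1O[C@](C)(CCOCc2ccc(OC)cc2)[C@@H](Br)[C@@H]1O | intermediate
30 | C17 triethylsilyl ether of 29 | CO[C@@H](C[C@@H](C)CCc1nc(co1)/C(C)=C/C(=O)N(C)OC)[C@H]1O[C@](C)(CCOCc2ccc(OC)cc2)[C@@H](Br)[C@@H]1O[Si](CC)(CC)CC | intermediate
31 | enal (C5 aldehyde, (6E); C17 OTES) | CO[C@@H](C[C@@H](C)CCc1nc(co1)/C(C)=C/C=O)[C@H]1O[C@](C)(CCOCc2ccc(OC)cc2)[C@@H](Br)[C@@H]1O[Si](CC)(CC)CC | intermediate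
32 | cis-but-2-ene | C/C=C\C | starting material
33 | crotylborane, [(2Z)-but-2-en-1-yl]diisopinocampheylborane (isopinocampheyl groups from (−)-α-pinene) | C/C=C\CB([C@H]1C[C@H]2C[C@@H]([C@@H]1C)C2(C)C)[C@H]1C[C@H]2C[C@@H]([C@@H]1C)C2(C)C | intermediate
34 | syn homoallylic alcohol (C5 OH, C4 methyl, C3 vinyl; C17 OTES) | CO[C@@H](C[C@@H](C)CCc1nc(co1)/C(C)=C/[C@H](O)[C@@H](C)C=C)[C@H]1O[C@](C)(CCOCc2ccc(OC)cc2)[C@@H](Br)[C@@H]1O[Si](CC)(CC)CC | intermediate
35 | C5 tert-butyldimethylsilyl ether of 34 (C17 OTES) | CO[C@@H](C[C@@H](C)CCc1nc(co1)/C(C)=C/[C@H](O[Si](C)(C)C(C)(C)C)[C@@H](C)C=C)[C@H]1O[C@](C)(CCOCc2ccc(OC)cc2)[C@@H](Br)[C@@H]1O[Si](CC)(CC)CC | intermediate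
36 | C17 alcohol (C5 OTBS, C21 OPMB, C3 vinyl) | CO[C@@H](C[C@@H](C)CCc1nc(co1)/C(C)=C/[C@H](O[Si](C)(C)C(C)(C)C)[C@@H](C)C=C)[C@H]1O[C@](C)(CCOCc2ccc(OC)cc2)[C@@H](Br)[C@@H]1O | intermediate
37 | acryloyl chloride | C=CC(=O)Cl | starting material
38 | acrylate ester diene with PMB-protected hydroxyethyl stub | CO[C@@H](C[C@@H](C)CCc1nc(co1)/C(C)=C/[C@H](O[Si](C)(C)C(C)(C)C)[C@@H](C)C=C)[C@H]1O[C@](C)(CCOCc2ccc(OC)cc2)[C@@H](Br)[C@@H]1OC(=O)C=C | intermediate
39 | macrolide with PMB-protected hydroxyethyl stub (2E, C5 OTBS) | CO[C@H]1C[C@@H](C)CCc2nc(co2)/C(C)=C/[C@H](O[Si](C)(C)C(C)(C)C)[C@@H](C)/C=C/C(=O)O[C@@H]2[C@@H]1O[C@](C)(CCOCc3ccc(OC)cc3)[C@H]2Br | intermediate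
40 | macrolide C21 primary alcohol | CO[C@H]1C[C@@H](C)CCc2nc(co2)/C(C)=C/[C@H](O[Si](C)(C)C(C)(C)C)[C@@H](C)/C=C/C(=O)O[C@@H]2[C@@H]1O[C@](C)(CCO)[C@H]2Br | intermediate
41 | macrolide C21 aldehyde | CO[C@H]1C[C@@H](C)CCc2nc(co2)/C(C)=C/[C@H](O[Si](C)(C)C(C)(C)C)[C@@H](C)/C=C/C(=O)O[C@@H]2[C@@H]1O[C@](C)(CC=O)[C@H]2Br | intermediate
42 | (R)-lactic acid | C[C@@H](O)C(=O)O | starting material
43 | pivalaldehyde | CC(C)(C)C=O | starting material
44 | (2R,5R)-2-tert-butyl-5-methyl-1,3-dioxolan-4-one (cis) | C[C@H]1O[C@@H](C(C)(C)C)OC1=O | intermediate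
45 | allyl bromide | C=CCBr | starting material
46 | lithium enolate of 44 | CC1=C([O-])O[C@H](C(C)(C)C)O1.[Li+] | intermediate
47 | (2R,5S)-2-tert-butyl-5-methyl-5-(prop-2-en-1-yl)-1,3-dioxolan-4-one | C[C@@]1(CC=C)O[C@@H](C(C)(C)C)OC1=O | intermediate
48 | ozonide of 47 (1,2,4-trioxolan-3-ylmethyl dioxolanone) | C[C@@]1(CC2OCOO2)O[C@@H](C(C)(C)C)OC1=O | intermediate
49 | hydroxyethyl dioxolanone, (2R,5S)-2-tert-butyl-5-(2-hydroxyethyl)-5-methyl-1,3-dioxolan-4-one | C[C@@]1(CCO)O[C@@H](C(C)(C)C)OC1=O | intermediate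
50 | (3S)-3-hydroxy-3-methyloxolan-2-one | C[C@@]1(O)C(=O)OCC1 | intermediate
51 | [(3S)-3-carboxy-3-hydroxybutyl]triphenylphosphonium bromide | C[C@@](CC[P+](c1ccccc1)(c1ccccc1)c1ccccc1)(O)C(=O)O.[Br-] | intermediate
52 | 2-(trimethylsilyl)ethanol | C[Si](C)(C)CCO | starting material
53 | {(3S)-3-hydroxy-3-methyl-4-oxo-4-[2-(trimethylsilyl)ethoxy]butyl}triphenylphosphonium bromide | C[C@@](CC[P+](c1ccccc1)(c1ccccc1)c1ccccc1)(O)C(=O)OCC[Si](C)(C)C.[Br-] | intermediate
54 | {(3S)-3-methyl-4-oxo-3-(triethylsilyloxy)-4-[2-(trimethylsilyl)ethoxy]butyl}triphenylphosphonium bromide | C[C@@](CC[P+](c1ccccc1)(c1ccccc1)c1ccccc1)(O[Si](CC)(CC)CC)C(=O)OCC[Si](C)(C)C.[Br-] | intermediate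
55 | phosphorus ylide from 54 | C[C@@](CC=P(c1ccccc1)(c1ccccc1)c1ccccc1)(O[Si](CC)(CC)CC)C(=O)OCC[Si](C)(C)C | intermediate
56 | fully protected target (21Z; C5 OTBS, C24 OTES, 2-(trimethylsilyl)ethyl ester) | CO[C@H]1C[C@@H](C)CCc2nc(co2)/C(C)=C/[C@H](O[Si](C)(C)C(C)(C)C)[C@@H](C)/C=C/C(=O)O[C@@H]2[C@@H]1O[C@](C)(C/C=C\C[C@](C)(O[Si](CC)(CC)CC)C(=O)OCC[Si](C)(C)C)[C@H]2Br | intermediate
57 | CNP0163177.2 | CO[C@H]1C[C@@H](C)CCc2nc(co2)/C(C)=C/[C@H](O)[C@@H](C)/C=C/C(=O)O[C@@H]2[C@@H]1O[C@](C)(C/C=C\C[C@](C)(O)C(=O)O)[C@H]2Br | target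

**Totals**
Total step count: 35.
Longest linear sequence: 27 steps from (S)-citronellal (steps 1–8, 11–27, 34 and 35).

**Steps most likely to fail**

1. Step 25 (ring-closing metathesis). The ruthenium carbene may be held by the oxazole nitrogen, or intermolecular cross-metathesis may outrun the entropically demanding 18-ring closure and give oligomers; E/Z equilibration may also stay incomplete. The fallback sets out from alcohol 36 and comes back at macrolide 39. Cross-metathesis of the C3 vinyl group of 36 with methyl acrylate (second-generation Hoveyda–Grubbs catalyst (H2IMes)Cl2Ru=CH(C6H4-2-Oi-Pr), CH2Cl2, 40 °C) should give the (E)-methyl enoate F1, so that the C2=C3 bond is still made by metathesis but without a ring constraint. Hydrolysis with LiOH in THF/H2O should give the seco acid F2. Yamaguchi macrolactonisation (2,4,6-trichlorobenzoyl chloride, Et3N; then DMAP, toluene, high dilution) onto the C17 hydroxyl then closes the same ring to 39.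

2. Step 18 (bromoetherification). Facial selectivity of bromonium formation may be poor, or the free allylic C17 hydroxyl may take part, giving the C18/C19 diastereomer or bromohydrin-type products. The fallback sets out from enone 26 and comes back at bromo-oxolane alcohol 29; it cyclises a substrate with a single hydroxyl and a bulky allylic silyloxy group that shields one alkene face. Zn(BH4)2 reduction of 26 under chelation through the MOM ether should give the anti alcohol F3, and TBSOTf/2,6-lutidine the C17 silyl ether F4. TMSOTf/2,2′-bipyridyl followed by water should give the C16 alcohol F5, and NBS in MeCN the bromo-oxolane silyl ether F6. Bu4NF then gives 29.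

3. Step 34 (Wittig olefination). The basic ylide may trigger β-elimination of the ring oxygen from the β-alkoxy aldehyde or add to the macrocyclic enoate, and Z-selectivity may erode. The fallback sets out from aldehyde 41 (with dioxolanone 47 for the partner) and comes back at 56; it replaces the carbonyl olefination by a non-basic methylenation and a Z-selective cross-metathesis. Takai–Lombardo methylenation of 41 (Zn, CH2Br2, TiCl4, THF) should give the terminal alkene F7. Separately, opening of 47 with 2-(trimethylsilyl)ethanol and NaH (cat.) should give the hydroxy ester F8, and TESOTf/2,6-lutidine the silyl ether F9. Cross-metathesis of F7 with an excess of F9 under a Z-selective cyclometalated ruthenium catalyst, Ru(NO3)(=CH-C6H4-2-Oi-Pr)(NHC) with NHC = C–H-activated 1-(1-adamantyl)-3-(2,6-diisopropylphenyl)imidazolin-2-ylidene, which does not engage the E-enoate or the trisubstituted alkene, should give 56.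

**Further compounds**
F1 | step 25 | (E)-methyl enoate hydroxy ester (C1 methyl ester, 2E, C17 OH, C5 OTBS, C21 OPMB) | CO[C@@H](C[C@@H](C)CCc1nc(co1)/C(C)=C/[C@H](O[Si](C)(C)C(C)(C)C)[C@@H](C)/C=C/C(=O)OC)[C@H]1O[C@](C)(CCOCc2ccc(OC)cc2)[C@@H](Br)[C@@H]1O
F2 | step 25 | seco acid (C1 acid, 2E, C17 OH) | CO[C@@H](C[C@@H](C)CCc1nc(co1)/C(C)=C/[C@H](O[Si](C)(C)C(C)(C)C)[C@@H](C)/C=C/C(=O)O)[C@H]1O[C@](C)(CCOCc2ccc(OC)cc2)[C@@H](Br)[C@@H]1O
F3 | step 18 | anti alcohol (C17 OH, C16 OMOM) | CON(C)C(=O)/C=C(\C)c1coc(CC[C@H](C)C[C@H](OC)[C@@H](OCOC)[C@@H](O)/C=C(\C)CCOCc2ccc(OC)cc2)n1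
F4 | step 18 | C17 tert-butyldimethylsilyl ether (C16 OMOM) | CON(C)C(=O)/C=C(\C)c1coc(CC[C@H](C)C[C@H](OC)[C@@H](OCOC)[C@@H](O[Si](C)(C)C(C)(C)C)/C=C(\C)CCOCc2ccc(OC)cc2)n1
F5 | step 18 | C16 alcohol (C17 OTBS) | CON(C)C(=O)/C=C(\C)c1coc(CC[C@H](C)C[C@H](OC)[C@@H](O)[C@@H](O[Si](C)(C)C(C)(C)C)/C=C(\C)CCOCc2ccc(OC)cc2)n1
F6 | step 18 | bromo-oxolane C17 tert-butyldimethylsilyl ether | CO[C@@H](C[C@@H](C)CCc1nc(co1)/C(C)=C/C(=O)N(C)OC)[C@H]1O[C@](C)(CCOCc2ccc(OC)cc2)[C@@H](Br)[C@@H]1O[Si](C)(C)C(C)(C)C
F7 | step 34 | macrolide with C19 allyl group (C21=CH2) | CO[C@H]1C[C@@H](C)CCc2nc(co2)/C(C)=C/[C@H](O[Si](C)(C)C(C)(C)C)[C@@H](C)/C=C/C(=O)O[C@@H]2[C@@H]1O[C@](C)(CC=C)[C@H]2Br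
F8 | step 34 | 2-(trimethylsilyl)ethyl (2S)-2-hydroxy-2-methylpent-4-enoate | C[C@@](CC=C)(O)C(=O)OCC[Si](C)(C)C
F9 | step 34 | 2-(trimethylsilyl)ethyl (2S)-2-methyl-2-(triethylsilyloxy)pent-4-enoate | C[C@@](CC=C)(O[Si](CC)(CC)CC)C(=O)OCC[Si](C)(C)C
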